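**Retrosynthetic overview**

1. Target 22 ⇒ epoxide 21 ⇒ bromo alcohol 20: the oxepane bridge (O9–C7) is cut back to a β-epoxide and the C10 hydroxyl. C10–OH and C12–Br go back to the enone of pyranone 17, and the C14 gem-dimethyl group to hemiketal 16.
2. 16 ⇒ 14: the strategy rests on the pyran C10–C11–C12–C14–O17–C18, read as the ring-expanded form of a 5-methylfuran-2-yl tertiary carbinol (C10 = furan C2, C14 = methyl-bearing furan C5, C18 = carbinol carbon). Achmatowicz oxidation forms O17–C14.
3. 14 ⇒ 12: C18 is set by chelation-controlled addition of MeMgBr to a furyl ketone made from Weinreb amide 9 and 2-methylfuran.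
4. 9 ⇒ 7 ⇒ 3 + 5: the cyclohexene with C5 and C20 cis comes from ring-closing metathesis of an Evans syn-aldol adduct.
5. Ring order: cyclohexene (step 4), pyran (step 9), oxepane bridge of the 2-oxabicyclo[3.2.2]nonane (step 14).

Key step: step 9

Remark on numbering: labels such as C10 or O17 give the position of the heavy atom in the target SMILES, counted from 1 (C5 carries the acetate, C7 the ring methyl C8 and O9, C12 the bromine, C14 the gem-dimethyl group, C18 the methyl C19, C22 the free hydroxyl).
Assumption: aldehyde 5 isomerises to the conjugated aldehyde on standing, so it is kept as a cold solution and used at once.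

**Route**

Step 1
Reactants: 1 (R)-4-benzyl-1,3-oxazolidin-2-one; 2 pent-4-enoyl chloride
Product: 3 (R)-4-benzyl-3-(pent-4-enoyl)-1,3-oxazolidin-2-one
Conditions: n-BuLi, THF, −78 °C; then 2, −78 → 0 °C
Reagents that add atoms: none
Why: N-acylation of the lithiated oxazolidinone by an acid chloride, a standard preparation of an Evans imide that touches no stereocentre.

Step 2
Reactants: 4 3-methylbut-3-en-1-ol
Product: 5 3-methylbut-3-enal
Conditions: Dess–Martin periodinane, CH2Cl2, 0 °C → rt; filtered through a short silica pad, used as a cold solution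
Reagents that add atoms: none
Why: Dess–Martin oxidation of a primary alcohol under near-neutral conditions, chosen so that the β,γ-olefin does not move into conjugation.

Step 3
Reactants: 3 (R)-4-benzyl-3-(pent-4-enoyl)-1,3-oxazolidin-2-one; 5 3-methylbut-3-enal
Product: 7 (R)-4-benzyl-3-[(2R,3S)-3-hydroxy-5-methyl-2-(prop-2-en-1-yl)hex-5-enoyl]-1,3-oxazolidin-2-one, via boron enolate 6 (not isolated)
Conditions: Bu2BOTf, i-Pr2NEt, CH2Cl2, 0 °C; then 5, −78 → 0 °C; then pH 7 buffer, MeOH, 30% H2O2, 0 °C
Reagents that add atoms: none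
Why: Evans syn-aldol addition, in which the Z-boron enolate reacts through a Zimmerman–Traxler chair on the face away from the benzyl group; this sets C20 (R) and C5 (S) syn, which becomes cis on the ring.

Step 4
Reactants: 7 (R)-4-benzyl-3-[(2R,3S)-3-hydroxy-5-methyl-2-(prop-2-en-1-yl)hex-5-enoyl]-1,3-oxazolidin-2-one
Product: 8 (R)-4-benzyl-3-[(1R,6S)-6-hydroxy-4-methylcyclohex-3-ene-1-carbonyl]-1,3-oxazolidin-2-one
Conditions: second-generation Grubbs catalyst RuCl2(=CHPh)(PCy3)(SIMes) (3 mol %), CH2Cl2 (0.01 M), 40 °C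
Reagents that add atoms: none
Why: ring-closing metathesis of the monosubstituted and the 1,1-disubstituted olefin closes the six-membered ring with the trisubstituted C7=C22 bond and loss of ethene, and it tolerates the free hydroxyl and the imide and involves no stereocentre.

Step 5
Reactants: 8 (R)-4-benzyl-3-[(1R,6S)-6-hydroxy-4-methylcyclohex-3-ene-1-carbonyl]-1,3-oxazolidin-2-one
Product: 9 (1R,6S)-6-hydroxy-N-methoxy-N,4-dimethylcyclohex-3-ene-1-carboxamide
Conditions: MeONHMe·HCl, AlMe3, THF–CH2Cl2, −10 °C → rt
Reagents that add atoms: N,O-dimethylhydroxylamine hydrochloride, CNOC.Cl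
Why: transamination of the imide with the aluminium amide (Weinreb amide formation), assisted by the free β-hydroxyl, releases the auxiliary without epimerising C20.

Step 6
Reactants: 9 (1R,6S)-6-hydroxy-N-methoxy-N,4-dimethylcyclohex-3-ene-1-carboxamide; 10 2-methylfuran
Product: 12 [(1R,6S)-6-hydroxy-4-methylcyclohex-3-en-1-yl](5-methylfuran-2-yl)methanone, via 5-methyl-2-furyllithium 11 (not isolated)
Conditions: 10 (3.2 equiv), n-BuLi (3.0 equiv), THF, 0 °C → rt; then 9, −78 → 0 °C; cold aqueous quench
Reagents that add atoms: none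
Why: acyl substitution of a Weinreb amide by an aryllithium, in which the first equivalent deprotonates the hydroxyl and the chelated tetrahedral intermediate prevents over-addition, so the cis β-hydroxy ketone should be released only on the cold quench.

Step 7
Reactants: 12 [(1R,6S)-6-hydroxy-4-methylcyclohex-3-en-1-yl](5-methylfuran-2-yl)methanone
Product: 13 (1S,6R)-6-[(1S)-1-hydroxy-1-(5-methylfuran-2-yl)ethyl]-3-methylcyclohex-3-en-1-ol
Conditions: MeMgBr (3.5 equiv, Et2O solution), CH2Cl2, −78 → −40 °C
Reagents that add atoms: methylmagnesium bromide, C[Mg]Br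
Why: chelation-controlled Grignard addition, in which the magnesium alkoxide at C5 binds the ketone oxygen in a six-membered chelate cis-fused to the cyclohexene and methyl attacks from the convex face (the side of H20), which sets C18 as S; adding the furyl nucleophile to the methyl ketone through the same chelate would give the C18 epimer, hence this order.

Step 8
Reactants: 13 (1S,6R)-6-[(1S)-1-hydroxy-1-(5-methylfuran-2-yl)ethyl]-3-methylcyclohex-3-en-1-ol
Product: 14 (1S,6R)-6-[(1S)-1-hydroxy-1-(5-methylfuran-2-yl)ethyl]-3-methylcyclohex-3-en-1-yl acetate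
Conditions: Ac2O (1.3 equiv), pyridine, DMAP (5 mol %), CH2Cl2, 0 °C
Reagents that add atoms: acetic anhydride, CC(=O)OC(C)=O
Why: selective acylation of the secondary C5 hydroxyl, since the tertiary furyl carbinol is too hindered to react under these basic conditions, which also spare the acid-labile carbinol.

Step 9
Reactants: 14 (1S,6R)-6-[(1S)-1-hydroxy-1-(5-methylfuran-2-yl)ethyl]-3-methylcyclohex-3-en-1-yl acetate
Product: 16 (1S,6R)-6-[(2S)-6-hydroxy-2,6-dimethyl-3-oxo-3,6-dihydro-2H-pyran-2-yl]-3-methylcyclohex-3-en-1-yl acetate (anomeric mixture at C14), via Z-ene-dione 15 (not isolated)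
Conditions: VO(acac)2 (5 mol %), t-BuOOH (1.2 equiv, decane solution), CH2Cl2, 0 °C → rt
Reagents that add atoms: tert-butyl hydroperoxide, CC(C)(C)OO
Why: Achmatowicz rearrangement in its VO(acac)2/t-BuOOH form: the tertiary C18 hydroxyl binds vanadium, the peroxide oxygen is delivered to the adjacent C10=C11 bond of the furan, the oxidised furan opens to the Z-ene-dione 15, and O17 adds to the C14 ketone. The closest known reaction type is the oxidative ring expansion of furfuryl alcohols to 6-hydroxy-2H-pyran-3(6H)-ones, which accepts tertiary carbinols and 5-alkylfurans. The pyran closes by 6-exo-trig hemiketalisation (O17–C14), leaving C10 as the ketone and C11=C12 as the enone. The only new stereocentre is the hemiketal carbon C14, which forms without control as an anomeric mixture and is erased in step 10; C18, C20 and C5 are untouched because C18 bears no hydrogen and the medium is neutral. The step needs chemoselectivity for the furan over the trisubstituted ring olefin, which is secured by the far higher electron density of the 2,5-dialkylfuran and by hydroxyl-directed delivery, the ring olefin being only bishomoallylic to the C18 hydroxyl.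

Step 10
Reactants: 16 (1S,6R)-6-[(2S)-6-hydroxy-2,6-dimethyl-3-oxo-3,6-dihydro-2H-pyran-2-yl]-3-methylcyclohex-3-en-1-yl acetate
Product: 17 (1S,6R)-3-methyl-6-[(2S)-2,6,6-trimethyl-3-oxo-3,6-dihydro-2H-pyran-2-yl]cyclohex-3-en-1-yl acetate
Conditions: AlMe3 (4 equiv, hexane solution), CH2Cl2, −78 → 0 °C
Reagents that add atoms: trimethylaluminium, C[Al](C)C
Why: C-methylation of a lactol-type centre with AlMe3, in which the aluminium hemiketalate ionises to the cyclic oxocarbenium ion and takes methyl from aluminium; C14 becomes CMe2 so both anomers converge, and the neopentyl C10 ketone and the acetate should react more slowly at or below 0 °C.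

Step 11
Reactants: 17 (1S,6R)-3-methyl-6-[(2S)-2,6,6-trimethyl-3-oxo-3,6-dihydro-2H-pyran-2-yl]cyclohex-3-en-1-yl acetate
Product: 19 (1S,6R)-6-[(2S,5S)-5-bromo-2,6,6-trimethyl-3-oxooxan-2-yl]-3-methylcyclohex-3-en-1-yl acetate (used crude), via β-bromo silyl enol ether 18 (not isolated)
Conditions: Me3SiBr (1.5 equiv), 2,6-di-tert-butyl-4-methylpyridine (0.2 equiv), CH2Cl2, −78 → −40 °C; then 1 M aqueous citric acid–THF, 0 °C
Reagents that add atoms: bromotrimethylsilane, C[Si](C)(C)Br
Why: 1,4-addition of Me3SiBr to the enone (conjugate hydrobromination through the silyl enol ether) avoids free HBr and so spares the ring olefin; bromide should enter axially, anti to the pseudoaxial C14 methyl, in the half-chair where the branched C20 substituent is pseudoaxial and the small C19 methyl lies in the enone plane (the 2-alkyl ketone effect), which places Br cis to C19 (12S).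

Step 12
Reactants: 19 (1S,6R)-6-[(2S,5S)-5-bromo-2,6,6-trimethyl-3-oxooxan-2-yl]-3-methylcyclohex-3-en-1-yl acetate
Product: 20 (1S,6R)-6-[(2S,3S,5S)-5-bromo-3-hydroxy-2,6,6-trimethyloxan-2-yl]-3-methylcyclohex-3-en-1-yl acetate
Conditions: LiBH(s-Bu)3 (L-Selectride, 1.3 equiv), THF, −78 °C; then AcOH, −78 °C
Reagents that add atoms: none
Why: trialkylborohydride reduction, in which the reagent is too large for the axial trajectory (syn-axial to C12–Br in one chair and to H12 in the other) and should add along the equatorial vector, antiperiplanar to the C18–O17 bond, in the chair with C19 axial and C20 and Br equatorial; this gives the axial C10 alcohol cis to C20 (10S), and at −78 °C reduction should outrun E1cB loss of HBr.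

Step 13
Reactants: 20 (1S,6R)-6-[(2S,3S,5S)-5-bromo-3-hydroxy-2,6,6-trimethyloxan-2-yl]-3-methylcyclohex-3-en-1-yl acetate
Product: 21 (1S,3S,4R,6R)-4-[(2S,3S,5S)-5-bromo-3-hydroxy-2,6,6-trimethyloxan-2-yl]-1-methyl-7-oxabicyclo[4.1.0]heptan-3-yl acetate
Conditions: dimethyldioxirane (1.2 equiv, acetone solution), CH2Cl2, −20 → 0 °C
Reagents that add atoms: dimethyldioxirane, CC1(C)OO1
Why: dioxirane epoxidation of the trisubstituted olefin, in which the bulky C20 substituent sits equatorial and the cis C5 acetate axial and shields the lower face; oxygen should therefore arrive on the upper face, anti to both (C7 S, C22 R), under neutral conditions that allow the epoxide to be isolated.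

Step 14
Reactants: 21 (1S,3S,4R,6R)-4-[(2S,3S,5S)-5-bromo-3-hydroxy-2,6,6-trimethyloxan-2-yl]-1-methyl-7-oxabicyclo[4.1.0]heptan-3-yl acetate
Product: 22 (1R,2S,5S,7S,9R,10R,12S)-5-bromo-10-hydroxy-2,4,4,9-tetramethyl-3,8-dioxatricyclo[7.2.2.0(2,7)]tridecan-12-yl acetate (the target)
Conditions: (1S)-10-camphorsulfonic acid (10 mol %), CH2Cl2–(CF3)2CHOH 4:1, −20 → 0 °C
Reagents that add atoms: none
Why: acid-promoted epoxy-alcohol cyclisation (7-endo at the tertiary carbon): the protonated epoxide carries most of its positive charge at C7, the C10 hydroxyl on the lower face attacks C7 anti to the departing oxygen with inversion (7R), and the epoxide oxygen stays on C22 as the hydroxyl (22R), which closes the oxepane of the 2-oxabicyclo[3.2.2]nonane.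

**Compound list**

1 | (R)-4-benzyl-1,3-oxazolidin-2-one | O=C1N[C@H](Cc2ccccc2)CO1 | starting material
2 | pent-4-enoyl chloride | C=CCCC(Cl)=O | starting material
3 | (R)-4-benzyl-3-(pent-4-enoyl)-1,3-oxazolidin-2-one | C=CCCC(=O)N1[C@H](Cc2ccccc2)COC1=O | intermediate
4 | 3-methylbut-3-en-1-ol | CC(=C)CCO | starting material
5 | 3-methylbut-3-enal | CC(=C)CC=O | intermediate
6 | (Z)-dibutylboron enolate of 3 | C=CC/C=C(\OB(CCCC)CCCC)N1[C@H](Cc2ccccc2)COC1=O | intermediate
7 | (R)-4-benzyl-3-[(2R,3S)-3-hydroxy-5-methyl-2-(prop-2-en-1-yl)hex-5-enoyl]-1,3-oxazolidin-2-one | C=CC[C@H]([C@@H](O)CC(C)=C)C(=O)N1[C@H](Cc2ccccc2)COC1=O | intermediate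
8 | (R)-4-benzyl-3-[(1R,6S)-6-hydroxy-4-methylcyclohex-3-ene-1-carbonyl]-1,3-oxazolidin-2-one | O[C@H]1CC(C)=CC[C@H]1C(=O)N2[C@H](Cc3ccccc3)COC2=O | intermediate
9 | (1R,6S)-6-hydroxy-N-methoxy-N,4-dimethylcyclohex-3-ene-1-carboxamide | O[C@H]1CC(C)=CC[C@H]1C(=O)N(C)OC | intermediate
10 | 2-methylfuran | Cc1ccco1 | starting material
11 | 5-methyl-2-furyllithium | [Li]c1ccc(C)o1 | intermediate
12 | [(1R,6S)-6-hydroxy-4-methylcyclohex-3-en-1-yl](5-methylfuran-2-yl)methanone | O[C@H]1CC(C)=CC[C@H]1C(=O)c2ccc(C)o2 | intermediate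
13 | (1S,6R)-6-[(1S)-1-hydroxy-1-(5-methylfuran-2-yl)ethyl]-3-methylcyclohex-3-en-1-ol | O[C@H]1CC(C)=CC[C@H]1[C@](C)(O)c2ccc(C)o2 | intermediate
14 | (1S,6R)-6-[(1S)-1-hydroxy-1-(5-methylfuran-2-yl)ethyl]-3-methylcyclohex-3-en-1-yl acetate | CC(=O)O[C@H]1CC(C)=CC[C@H]1[C@](C)(O)c1ccc(C)o1 | intermediate
15 | (1S,6R)-6-[(2S,4Z)-2-hydroxy-3,6-dioxohept-4-en-2-yl]-3-methylcyclohex-3-en-1-yl acetate | CC(=O)O[C@H]1CC(C)=CC[C@H]1[C@](C)(O)C(=O)/C=C\C(C)=O | intermediate
16 | (1S,6R)-6-[(2S)-6-hydroxy-2,6-dimethyl-3-oxo-3,6-dihydro-2H-pyran-2-yl]-3-methylcyclohex-3-en-1-yl acetate (anomeric mixture) | CC(=O)O[C@H]1CC(C)=CC[C@H]1[C@]2(C)OC(C)(O)C=CC2=O | intermediate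
17 | (1S,6R)-3-methyl-6-[(2S)-2,6,6-trimethyl-3-oxo-3,6-dihydro-2H-pyran-2-yl]cyclohex-3-en-1-yl acetate | CC(=O)O[C@H]1CC(C)=CC[C@H]1[C@]2(C)OC(C)(C)C=CC2=O | intermediate
18 | trimethylsilyl enol ether of 19 (C10–OSiMe3, C10=C11, 12S bromide) | CC(=O)O[C@H]1CC(C)=CC[C@H]1[C@]2(C)OC(C)(C)[C@@H](Br)C=C2O[Si](C)(C)C | intermediate
19 | (1S,6R)-6-[(2S,5S)-5-bromo-2,6,6-trimethyl-3-oxooxan-2-yl]-3-methylcyclohex-3-en-1-yl acetate | CC(=O)O[C@H]1CC(C)=CC[C@H]1[C@]2(C)OC(C)(C)[C@@H](Br)CC2=O | intermediate
20 | (1S,6R)-6-[(2S,3S,5S)-5-bromo-3-hydroxy-2,6,6-trimethyloxan-2-yl]-3-methylcyclohex-3-en-1-yl acetate | CC(=O)O[C@H]1CC(C)=CC[C@H]1[C@]2(C)OC(C)(C)[C@@H](Br)C[C@@H]2O | intermediate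
21 | (1S,3S,4R,6R)-4-[(2S,3S,5S)-5-bromo-3-hydroxy-2,6,6-trimethyloxan-2-yl]-1-methyl-7-oxabicyclo[4.1.0]heptan-3-yl acetate | CC(=O)O[C@H]1C[C@]2(C)O[C@@H]2C[C@H]1[C@]3(C)OC(C)(C)[C@@H](Br)C[C@@H]3O | intermediate
22 | (1R,2S,5S,7S,9R,10R,12S)-5-bromo-10-hydroxy-2,4,4,9-tetramethyl-3,8-dioxatricyclo[7.2.2.0(2,7)]tridecan-12-yl acetate | CC(=O)O[C@H]1C[C@@]2(C)O[C@H]3C[C@H](Br)C(C)(C)O[C@@]3(C)[C@@H]1C[C@H]2O | target

**Step count and risks**

Total steps: 14. Longest linear sequence: 13 (steps 1 and 3 to 14; step 2 prepares aldehyde 5).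

Steps most likely to fail:

1. Step 11, poor facial selectivity of bromide delivery. The two half-chairs of enone 17 (C20 pseudoaxial or C19 pseudoaxial) may differ little in energy, so bromide may enter from both faces and the C12 epimer may form alongside 19. The fallback sets out from diol 13 and returns at 20, and uses the C5 hydroxyl as a temporary tether. Oxidation of 13 as in step 9 should give the hydroxy hemiketal F1. CSA with 4 Å molecular sieves in CH2Cl2 then closes the C5–O–C14 ketal to the bridged ketal enone F2, a cyclohexene-fused 2,9-dioxabicyclo[3.3.1]non-7-en-6-one. In F2, C20 and the ketal oxygen are held on one face of the pyranone. Me3SiBr then adds bromide on the open face, anti to the ketal bridge (the pattern of additions to levoglucosenone), through the silyl enol ether F3 to the bromo ketone F4. NaBH4/CeCl3·7H2O in MeOH at −78 °C reduces C10 from the same open face to the alcohol F5. AlMe3 in CH2Cl2 opens the ketal at C14 with methyl transfer, through the pyranyl oxocarbenium ion, to the diol F6. Ac2O/pyridine at 0 °C acetylates the more accessible C5 hydroxyl and gives 20.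

2. Step 14, misdirected ring closure. Attack of the C10 hydroxyl on the secondary carbon C22 through a chair (6-exo, leading to the 2-oxabicyclo[3.3.1]nonane skeleton) can compete with the boat-like 7-endo closure at C7. Capture of C7 by the carbonyl oxygen of the axial C5 acetate can also compete; with catalytic acid and no water this should be reversible. The fallback sets out from olefin 20 and returns at 22, and replaces the epoxide by a mercurinium ion, whose opening is strongly Markovnikov. Hg(OCOCF3)2 (divalent mercury) in CH2Cl2 at −20 °C, then aqueous NaCl, should give by intramolecular alkoxymercuration (C10–OH to the tertiary C7, anti to mercury) the organomercurial chloride F7. Oxidative demercuration (NaBH4, O2, DMF) then replaces mercury at C22 by hydroxyl, with oxygen expected to be captured on the open upper face of the bicycle.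

3. Step 12, loss of HBr or hydride delivery from the wrong face. The basic hydride may trigger E1cB elimination back to enone 17, or hydride may arrive along the axial vector and give the C10 epimer, which cannot close the bridge. The fallback sets out from 19 and returns at 20, and changes from substrate control with a basic hydride to catalyst control with a neutral borane. This is a Corey–Bakshi–Shibata reduction with the (R)-B-methyl oxazaborolidine derived from diphenylprolinol and catecholborane in toluene at −78 °C. The catalyst distinguishes the quaternary C18 side from the C11 methylene and should deliver hydride to the face that gives the 10S alcohol; catecholborane does not hydroborate the ring olefin at this temperature. No new compound is involved.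

Further compounds
F1 | step 11 | (1S,6R)-6-[(2S)-6-hydroxy-2,6-dimethyl-3-oxo-3,6-dihydro-2H-pyran-2-yl]-3-methylcyclohex-3-en-1-ol (anomeric mixture) | O[C@H]1CC(C)=CC[C@H]1[C@]2(C)OC(C)(O)C=CC2=O
F2 | step 11 | bridged ketal enone (C5–O–C14 ketal of F1; cyclohexene-fused 2,9-dioxabicyclo[3.3.1]non-7-en-6-one) | CC1=CC[C@@H]2[C@H](C1)O[C@]3(C)C=CC(=O)[C@@]2(C)O3
F3 | step 11 | trimethylsilyl enol ether of F4 (bromide at C12 anti to the ketal bridge) | CC1=CC[C@@H]2[C@H](C1)O[C@]3(C)[C@@H](Br)C=C(O[Si](C)(C)C)[C@@]2(C)O3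
F4 | step 11 | bridged ketal bromo ketone (12S) | CC1=CC[C@@H]2[C@H](C1)O[C@]3(C)[C@@H](Br)CC(=O)[C@@]2(C)O3
F5 | step 11 | bridged ketal bromo alcohol (10S,12S) | CC1=CC[C@@H]2[C@H](C1)O[C@]3(C)[C@@H](Br)C[C@H](O)[C@@]2(C)O3
F6 | step 11 | (1S,6R)-6-[(2S,3S,5S)-5-bromo-3-hydroxy-2,6,6-trimethyloxan-2-yl]-3-methylcyclohex-3-en-1-ol | O[C@H]1CC(C)=CC[C@H]1[C@]2(C)OC(C)(C)[C@@H](Br)C[C@@H]2O
F0 | step 12 | none | none
F7 | step 14 | chloromercurio analogue of 22 (HgCl in place of the C22 hydroxyl, same configuration) | CC(=O)O[C@H]1C[C@@]2(C)O[C@H]3C[C@H](Br)C(C)(C)O[C@@]3(C)[C@@H]1C[C@H]2[Hg]Cl
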